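## Retrosynthetic overview

1. Target 26 ⇐ enone 25: the C9 methyl is added last by a cuprate from the open face of the bicyclic enone.
2. 25 ⇐ hydroxy ketone 21 + (Z)-2-methylbut-2-enal 24: one C–O bond-forming event (angelate-transfer Tishchenko reduction) makes the C5 ester and sets the C3 carbinol.
3. 21 ⇐ keto aldehyde 20 by an aldol that closes the seven-membered ring; the C6 centre comes from triol 16 by a desymmetrising O-acetylation that also installs the C15 acetate.
4. 16 ⇐ cyclobutanone 11 ⇐ amide 8: a keteniminium–alkene [2+2] builds the cyclobutane and the six-membered ring in one step.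
5. 8 ⇐ enynal 2 + mixed zinc reagent 5 (the C11 carbinol is the only external source of chirality). Ring order: four- and six-membered rings together, then the seven-membered ring.

Assumption: atom labels C1–C11 are the tricyclo[5.4.0.0^2,8]undecane locants of the target (C12 = methyl on C9, C13 = methyl on C2, C14 = methyl on C6, C15 = acetoxymethyl carbon) and are used for every intermediate; the ligand hand in step 3 is assigned by analogy, in step 10 whichever hand delivers the drawn configuration is taken, and each would be confirmed in one test run (both enantiomers of each ligand are available).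

## Route

Step 1
Reactants: 1 (E)-3-methylpent-2-en-4-yn-1-ol
Product: 2 (E)-3-methylpent-2-en-4-ynal
Conditions: MnO2 (10 equiv), CH2Cl2, 23 °C
Reagents that add atoms: none
Why: Allylic alcohol oxidation on activated manganese dioxide stops at the aldehyde and leaves the E-olefin and the terminal alkyne untouched.

Step 2
Reactants: 3 ethyl 4-iodobutanoate
Product: 5 (4-ethoxy-4-oxobutyl)[(trimethylsilyl)methyl]zinc, via (4-ethoxy-4-oxobutyl)zinc iodide 4 (not isolated)
Conditions: Zn dust (1.5 equiv, activated with BrCH2CH2Br and Me3SiCl, 3 mol% each), THF, 40 °C; then Me3SiCH2Li (1.0 equiv, pentane), −78 → 0 °C; THF exchanged for Et2O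
Reagents that add atoms: zinc [Zn]; (trimethylsilyl)methyllithium [Li]C[Si](C)(C)C
Why: Direct zinc insertion into the primary C–I bond tolerates the ester, and transmetalation of the alkylzinc iodide with Me3SiCH2Li gives a mixed diorganozinc whose (trimethylsilyl)methyl group is a non-transferable ligand, so one equivalent of the iodide is enough.

Step 3
Reactants: 2 (E)-3-methylpent-2-en-4-ynal; 5 (4-ethoxy-4-oxobutyl)[(trimethylsilyl)methyl]zinc
Product: 6 ethyl (5S,6E)-5-hydroxy-7-methylnon-6-en-8-ynoate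
Conditions: 5 (1.6 equiv), Ti(OiPr)4 (2 equiv), (1R,2R)-1,2-bis(trifluoromethanesulfonamido)cyclohexane (8 mol%), Et2O, −20 °C; 1 M HCl
Reagents that add atoms: none
Why: Titanium/bis-sulfonamide-catalysed enantioselective 1,2-addition of a mixed diorganozinc to an enal, in which only the ester-bearing alkyl group is transferred; the ligand directs it to the Si face, which sets C11 as S.

Step 4
Reactants: 6 ethyl (5S,6E)-5-hydroxy-7-methylnon-6-en-8-ynoate
Product: 7 (5S,6E)-5-hydroxy-7-methyl-1-(pyrrolidin-1-yl)non-6-en-8-yn-1-one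
Conditions: pyrrolidine (5 equiv), 2-hydroxypyridine (20 mol%), PhMe, 80 °C
Reagents that add atoms: pyrrolidine C1CCNC1
Why: Aminolysis of the δ-hydroxy ester (through its δ-lactone) gives the tertiary amide needed for keteniminium formation without touching the carbinol centre.

Step 5
Reactants: 7 (5S,6E)-5-hydroxy-7-methyl-1-(pyrrolidin-1-yl)non-6-en-8-yn-1-one
Product: 8 (3E,5S)-3-methyl-9-oxo-9-(pyrrolidin-1-yl)non-3-en-1-yn-5-yl pivalate
Conditions: PivCl, pyridine, DMAP (10 mol%), CH2Cl2, 0 → 23 °C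
Reagents that add atoms: pivaloyl chloride CC(C)(C)C(=O)Cl
Why: Acylation gives a bulky ester that survives steps 6–8 and is removed in the hydride step 9 without a separate deprotection.

Step 6
Reactants: 8 (3E,5S)-3-methyl-9-oxo-9-(pyrrolidin-1-yl)non-3-en-1-yn-5-yl pivalate
Product: 11 7-ethynyl-7-methyl-6-oxobicyclo[3.1.1]heptan-2-yl pivalate, via keteniminium triflate 9 (not isolated), via cyclobutaniminium triflate 10 (not isolated)
Conditions: Tf2O (1.2 equiv), 2,4,6-collidine (2.2 equiv), ClCH2CH2Cl (0.01 M), −20 → 80 °C; then H2O, 60 °C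
Reagents that add atoms: water O; triflic anhydride O=S(=O)(OS(=O)(=O)C(F)(F)F)C(F)(F)F (counter-ion of 9 and 10 only)
Why: Ghosez–Snider intramolecular keteniminium–alkene [2+2]: the electrophilic central carbon C7 bonds to C1 and the cation-stabilised C2 closes onto C8, giving the bridged bicyclo[3.1.1]heptanone; suprafacial addition to the E-olefin puts C13 over the three-carbon bridge and the ethynyl group toward C7, and the C11 pivalate takes the position anti to C2 (least allylic strain, C–O bond out of conjugation), so it ends on the carbonyl-bridge face and fixes C1, C2 and C8.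

Step 7
Reactants: 11 7-ethynyl-7-methyl-6-oxobicyclo[3.1.1]heptan-2-yl pivalate; 12 dimethyl malonate
Product: 13 dimethyl 2-[7-ethynyl-7-methyl-2-(pivaloyloxy)bicyclo[3.1.1]heptan-6-ylidene]malonate
Conditions: TiCl4 (2 equiv), pyridine (4 equiv), THF, 0 → 23 °C
Reagents that add atoms: none
Why: Lehnert-type Knoevenagel condensation on the strained cyclobutanone, the only ketone present; no stereocentre is affected.

Step 8
Reactants: 13 dimethyl 2-[7-ethynyl-7-methyl-2-(pivaloyloxy)bicyclo[3.1.1]heptan-6-ylidene]malonate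
Product: 15 dimethyl 2-[7-ethynyl-7-methyl-2-(pivaloyloxy)bicyclo[3.1.1]heptan-6-yl]-2-methylmalonate, via lithium malonate enolate 14 (not isolated)
Conditions: LiBH(s-Bu)3 (1.1 equiv), THF, −78 °C; then MeI (5 equiv), DMPU, −78 → 23 °C
Reagents that add atoms: iodomethane CI; LiBH(s-Bu)3 [Li+].CCC(C)[BH-](C(C)CC)C(C)CC (lithium counter-ion of 14 only)
Why: Conjugate hydride reduction of the alkylidene malonate then C-methylation of the enolate; hydride enters C7 from the face opposite the ethynyl group (which blocks the other face across the cyclobutane), so C7–H points to the three-carbon bridge and C6 sits beside the ethynyl group, as ring closure later requires.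

Step 9
Reactants: 15 dimethyl 2-[7-ethynyl-7-methyl-2-(pivaloyloxy)bicyclo[3.1.1]heptan-6-yl]-2-methylmalonate
Product: 16 2-(7-ethynyl-2-hydroxy-7-methylbicyclo[3.1.1]heptan-6-yl)-2-methylpropane-1,3-diol
Conditions: LiAlH4 (6 equiv), THF, 0 → 40 °C; H2O, NaOH
Reagents that add atoms: none
Why: Hydride reduction turns both esters into hydroxymethyl groups and cleaves the pivalate in the same pot; C6 carries two identical arms, so no new stereocentre arises.

Step 10
Reactants: 16 2-(7-ethynyl-2-hydroxy-7-methylbicyclo[3.1.1]heptan-6-yl)-2-methylpropane-1,3-diol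
Product: 17 3-hydroxy-2-(7-ethynyl-2-hydroxy-7-methylbicyclo[3.1.1]heptan-6-yl)-2-methylpropyl acetate
Conditions: Et2Zn (20 mol%), ProPhenol (10 mol%, enantiomer chosen for the C6 configuration of 17), vinyl acetate (5 equiv), PhMe, −20 °C
Reagents that add atoms: vinyl acetate C=COC(C)=O
Why: Trost dinuclear zinc desymmetrising acylation: the 1,3-diol binds the two zinc centres as a bridging bis-alkoxide and acetyl is transferred to one of the two diastereotopic hydroxymethyl arms, the pocket telling the small methyl from the bulky cyclobutyl group; this C–O bond formation sets the quaternary C6 and puts the acetate on C15, while the non-chelating C11 hydroxyl stays free.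

Step 11
Reactants: 17 3-hydroxy-2-(7-ethynyl-2-hydroxy-7-methylbicyclo[3.1.1]heptan-6-yl)-2-methylpropyl acetate
Product: 19 2-(7-ethynyl-7-methyl-2-oxobicyclo[3.1.1]hept-3-en-6-yl)-2-methyl-3-oxopropyl acetate, via saturated keto aldehyde 18 (not isolated)
Conditions: IBX (4.5 equiv), DMSO, 23 °C; then 75 °C
Reagents that add atoms: none
Why: IBX oxidises both hydroxyls at room temperature and on warming dehydrogenates the cyclohexanone (Nicolaou IBX dehydrogenation) only toward C10 because C1 is a bridgehead; the quaternary aldehyde has no α-hydrogen and the neutral medium prevents acetyl migration, so C6 is not scrambled.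

Step 12
Reactants: 19 2-(7-ethynyl-7-methyl-2-oxobicyclo[3.1.1]hept-3-en-6-yl)-2-methyl-3-oxopropyl acetate
Product: 20 2-(7-acetyl-7-methyl-2-oxobicyclo[3.1.1]hept-3-en-6-yl)-2-methyl-3-oxopropyl acetate
Conditions: Ph3PAuNTf2 (3 mol%), H2O (5 equiv), 1,4-dioxane, 60 °C
Reagents that add atoms: water O
Why: Gold-catalysed Markovnikov hydration of the terminal alkyne gives the methyl ketone (C3, C4) under neutral conditions that spare the aldehyde, enone and acetate.

Step 13
Reactants: 20 2-(7-acetyl-7-methyl-2-oxobicyclo[3.1.1]hept-3-en-6-yl)-2-methyl-3-oxopropyl acetate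
Product: 21 (5-hydroxy-2,6-dimethyl-3,11-dioxotricyclo[5.4.0.0^2,8]undec-9-en-6-yl)methyl acetate
Conditions: n-Bu2BOTf (1.2 equiv), i-Pr2NEt (1.5 equiv), CH2Cl2 (5 mM), −78 → −20 °C; MeOH, pH 7 buffer
Reagents that add atoms: none
Why: Intramolecular boron aldol: only the methyl ketone can enolise (the enone is flanked by bridgeheads, the aldehyde has no α-hydrogen) and its enolate adds to the formyl group held next to it across the cyclobutane, closing the seven-membered ring; the boron-bridged chair forms on the formyl face next to the small C14 methyl, so O5 ends cis to C14 and trans to the acetoxymethyl arm.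

Step 14
Reactants: 22 angelic acid
Product: 23 (Z)-2-methylbut-2-en-1-ol
Conditions: LiAlH4, Et2O, 0 °C
Reagents that add atoms: none
Why: Hydride reduction of the acid to the allylic alcohol keeps the Z-olefin.

Step 15
Reactants: 23 (Z)-2-methylbut-2-en-1-ol
Product: 24 (Z)-2-methylbut-2-enal
Conditions: MnO2 (15 equiv), CH2Cl2, 0 °C, dark; filtered solution used at once
Reagents that add atoms: none
Why: Neutral heterogeneous allylic oxidation gives the labile Z-enal without acid or base that would isomerise it to the E-isomer.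

Step 16
Reactants: 21 (5-hydroxy-2,6-dimethyl-3,11-dioxotricyclo[5.4.0.0^2,8]undec-9-en-6-yl)methyl acetate; 24 (Z)-2-methylbut-2-enal
Product: 25 6-(acetoxymethyl)-3-hydroxy-2,6-dimethyl-11-oxotricyclo[5.4.0.0^2,8]undec-9-en-5-yl (Z)-2-methylbut-2-enoate
Conditions: SmI2 (25 mol%, premixed with 24 to give the trivalent samarium catalyst), 24 (5 equiv), THF, −10 °C, dark
Reagents that add atoms: none
Why: Proposed new method: angelate-transfer Evans–Tishchenko reduction — the trivalent samarium centre binds the C5 alkoxide and the C3 ketone, O5 adds to the Z-enal to give a hemiacetal, and the hemiacetal C–H shifts as hydride to C3 through a chair-like six-membered transition state, which turns the hemiacetal carbon into the angelate carbonyl (new C5–O–acyl bond) and delivers hydride to the C3 face syn to O5, giving the 3,5-anti hydroxy ester with C3–OH free; the Z-olefin takes no part in the hydride shift and is kept by working cold, in the dark and without acid or base; the closest known reaction is the Evans–Tishchenko reduction of β-hydroxy ketones with saturated or aromatic aldehydes, not yet shown with a Z-configured α-branched enal as the acyl source.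

Step 17
Reactants: 25 6-(acetoxymethyl)-3-hydroxy-2,6-dimethyl-11-oxotricyclo[5.4.0.0^2,8]undec-9-en-5-yl (Z)-2-methylbut-2-enoate
Product: 26 6-(acetoxymethyl)-3-hydroxy-2,6,9-trimethyl-11-oxotricyclo[5.4.0.0^2,8]undecan-5-yl (Z)-2-methylbut-2-enoate
Conditions: Me2CuLi (3 equiv), Et2O, −78 °C; NH4Cl
Reagents that add atoms: lithium dimethylcuprate [Li+].C[Cu-]C
Why: Gilman cuprate 1,4-addition to the enone; methyl enters C9 from the face of the C7–H bridge, anti to the methyl-bearing C2 bridge (as in additions to apoverbenone), and the trisubstituted angelate and the acetate do not react at −78 °C.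

## Compound list

1 | (E)-3-methylpent-2-en-4-yn-1-ol | C#C/C(C)=C/CO | starting material
2 | (E)-3-methylpent-2-en-4-ynal | C#C/C(C)=C/C=O | intermediate
3 | ethyl 4-iodobutanoate | CCOC(=O)CCCI | starting material
4 | (4-ethoxy-4-oxobutyl)zinc iodide | CCOC(=O)CCC[Zn]I | intermediate
5 | (4-ethoxy-4-oxobutyl)[(trimethylsilyl)methyl]zinc | CCOC(=O)CCC[Zn]C[Si](C)(C)C | intermediate
6 | ethyl (5S,6E)-5-hydroxy-7-methylnon-6-en-8-ynoate | C#C/C(C)=C/[C@@H](O)CCCC(=O)OCC | intermediate
7 | (5S,6E)-5-hydroxy-7-methyl-1-(pyrrolidin-1-yl)non-6-en-8-yn-1-one | C#C/C(C)=C/[C@@H](O)CCCC(=O)N1CCCC1 | intermediate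
8 | (3E,5S)-3-methyl-9-oxo-9-(pyrrolidin-1-yl)non-3-en-1-yn-5-yl pivalate | C#C/C(C)=C/[C@@H](OC(=O)C(C)(C)C)CCCC(=O)N1CCCC1 | intermediate
9 | 1-[(5S,6E)-7-methyl-5-(pivaloyloxy)nona-1,6-dien-8-yn-1-ylidene]pyrrolidin-1-ium triflate | C#C/C(C)=C/[C@@H](OC(=O)C(C)(C)C)CCC=C=[N+]1CCCC1.[O-]S(=O)(=O)C(F)(F)F | intermediate
10 | 1-[7-ethynyl-7-methyl-2-(pivaloyloxy)bicyclo[3.1.1]heptan-6-ylidene]pyrrolidin-1-ium triflate (stereo as in 11) | C#C[C@]1(C)[C@H]2CC[C@H](OC(=O)C(C)(C)C)[C@@H]1C2=[N+]1CCCC1.[O-]S(=O)(=O)C(F)(F)F | intermediate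
11 | 7-ethynyl-7-methyl-6-oxobicyclo[3.1.1]heptan-2-yl pivalate (C13 over the C9–C11 bridge; ethynyl toward C7; pivalate on the C7 face; C11 S) | C#C[C@]1(C)[C@H]2CC[C@H](OC(=O)C(C)(C)C)[C@@H]1C2=O | intermediate
12 | dimethyl malonate | COC(=O)CC(=O)OC | starting material
13 | dimethyl 2-[7-ethynyl-7-methyl-2-(pivaloyloxy)bicyclo[3.1.1]heptan-6-ylidene]malonate (stereo as in 11) | C#C[C@]1(C)[C@H]2CC[C@H](OC(=O)C(C)(C)C)[C@@H]1C2=C(C(=O)OC)C(=O)OC | intermediate
14 | lithium enolate of dimethyl 2-[7-ethynyl-7-methyl-2-(pivaloyloxy)bicyclo[3.1.1]heptan-6-yl]malonate (C7–H toward the C9–C11 bridge) | C#C[C@]1(C)[C@H]2CC[C@H](OC(=O)C(C)(C)C)[C@@H]1[C@H]2C(C(=O)OC)=C([O-])OC.[Li+] | intermediate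
15 | dimethyl 2-[7-ethynyl-7-methyl-2-(pivaloyloxy)bicyclo[3.1.1]heptan-6-yl]-2-methylmalonate (C6 and ethynyl cis across the cyclobutane) | C#C[C@]1(C)[C@H]2CC[C@H](OC(=O)C(C)(C)C)[C@@H]1[C@H]2C(C)(C(=O)OC)C(=O)OC | intermediate
16 | 2-(7-ethynyl-2-hydroxy-7-methylbicyclo[3.1.1]heptan-6-yl)-2-methylpropane-1,3-diol (ring stereo as in 15) | C#C[C@]1(C)[C@H]2CC[C@H](O)[C@@H]1[C@H]2C(C)(CO)CO | intermediate
17 | 3-hydroxy-2-(7-ethynyl-2-hydroxy-7-methylbicyclo[3.1.1]heptan-6-yl)-2-methylpropyl acetate (C6 as in the target: the acetylated arm is C15) | C#C[C@]1(C)[C@H]2CC[C@H](O)[C@@H]1[C@H]2[C@@](C)(COC(C)=O)CO | intermediate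
18 | 2-(7-ethynyl-7-methyl-2-oxobicyclo[3.1.1]heptan-6-yl)-2-methyl-3-oxopropyl acetate | C#C[C@]1(C)[C@H]2CCC(=O)[C@@H]1[C@H]2[C@@](C)(COC(C)=O)C=O | intermediate
19 | 2-(7-ethynyl-7-methyl-2-oxobicyclo[3.1.1]hept-3-en-6-yl)-2-methyl-3-oxopropyl acetate | C#C[C@]1(C)[C@H]2C=CC(=O)[C@@H]1[C@H]2[C@@](C)(COC(C)=O)C=O | intermediate
20 | 2-(7-acetyl-7-methyl-2-oxobicyclo[3.1.1]hept-3-en-6-yl)-2-methyl-3-oxopropyl acetate | CC(=O)[C@]1(C)[C@H]2C=CC(=O)[C@@H]1[C@H]2[C@@](C)(COC(C)=O)C=O | intermediate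
21 | (5-hydroxy-2,6-dimethyl-3,11-dioxotricyclo[5.4.0.0^2,8]undec-9-en-6-yl)methyl acetate (5-OH cis to C14 and trans to the acetoxymethyl group) | O[C@@H]1CC(=O)[C@]2(C)[C@@H]3[C@@H]([C@H]2C(=O)C=C3)[C@@]1(C)COC(C)=O | intermediate
22 | angelic acid [(Z)-2-methylbut-2-enoic acid] | C/C=C(/C)C(=O)O | starting material
23 | (Z)-2-methylbut-2-en-1-ol | C/C=C(/C)CO | intermediate
24 | (Z)-2-methylbut-2-enal | C/C=C(/C)C=O | intermediate
25 | 6-(acetoxymethyl)-3-hydroxy-2,6-dimethyl-11-oxotricyclo[5.4.0.0^2,8]undec-9-en-5-yl (Z)-2-methylbut-2-enoate (3-OH trans to the 5-ester) | C/C=C(/C)C(=O)O[C@@H]1C[C@@H](O)[C@]2(C)[C@@H]3[C@@H]([C@H]2C(=O)C=C3)[C@@]1(C)COC(C)=O | intermediate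
26 | 6-(acetoxymethyl)-3-hydroxy-2,6,9-trimethyl-11-oxotricyclo[5.4.0.0^2,8]undecan-5-yl (Z)-2-methylbut-2-enoate, CNP0212099.1 (3-OH trans to the 5-ester; 5-ester cis to C14; C12 anti to the C2 bridge) | C/C=C(/C)C(=O)O[C@@H]1C[C@@H](O)[C@]2(C)[C@@H]3[C@@H]([C@H]2C(=O)C[C@H]3C)[C@@]1(C)COC(C)=O | target

## Step count and risks

Total step count: 17. Longest linear sequence: 14 (steps 1, 3–13, 16, 17).

Steps most likely to fail:

Step 6 (keteniminium [2+2]; yield and facial control by the C11 pivalate). The fallback sets out from 6 and comes back at 11, using a free ketene instead of a keteniminium salt. Alcohol 6 is pivaloylated (PivCl, pyridine) to ethyl (5S,6E)-7-methyl-5-(pivaloyloxy)non-6-en-8-ynoate F1. The ethyl ester is cleaved with Me3SnOH to (5S,6E)-7-methyl-5-(pivaloyloxy)non-6-en-8-ynoic acid F2. Oxalyl chloride gives (5S,6E)-7-methyl-5-(pivaloyloxy)non-6-en-8-ynoyl chloride F3. Slow addition of F3 to Et3N in refluxing toluene generates (3E,5S)-3-methyl-9-oxonona-3,8-dien-1-yn-5-yl pivalate F4 (the ketene), which closes by the Corey–Snider thermal ketene–alkene [2+2] to 11.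

Step 10 (group-selective mono-acetylation of an all-alkyl quaternary diol). The fallback sets out from 16 and comes back at 17, replacing catalyst control by unselective mono-acetylation with separation and recycling. Triol 16 and trimethyl orthoacetate (cat. camphorsulfonic acid) give the cyclic orthoester 5-(7-ethynyl-2-hydroxy-7-methylbicyclo[3.1.1]heptan-6-yl)-2-methoxy-2,5-dimethyl-1,3-dioxane F5. Aqueous acetic acid opens F5 to a roughly 1:1 mixture of 17 and its C6 epimer 3-hydroxy-2-(7-ethynyl-2-hydroxy-7-methylbicyclo[3.1.1]heptan-6-yl)-2-methylpropyl acetate F6 (the other arm acetylated). The two are separated by chromatography, and F6 is returned to 16 with K2CO3 in methanol.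

Step 16 (the proposed new angelate-transfer Tishchenko step; risk of Z to E isomerisation of 24 or of a sluggish hydride shift). The fallback sets out from 21 and comes back at 25, using only known reactions. A standard Evans–Tishchenko reduction of 21 with benzaldehyde (SmI2 cat.) gives 6-(acetoxymethyl)-3-hydroxy-2,6-dimethyl-11-oxotricyclo[5.4.0.0^2,8]undec-9-en-5-yl benzoate F7. TESOTf and 2,6-lutidine then give 6-(acetoxymethyl)-2,6-dimethyl-11-oxo-3-(triethylsilyloxy)tricyclo[5.4.0.0^2,8]undec-9-en-5-yl benzoate F8. K2CO3 in methanol removes both esters to give 5-hydroxy-6-(hydroxymethyl)-2,6-dimethyl-3-(triethylsilyloxy)tricyclo[5.4.0.0^2,8]undec-9-en-11-one F9. AcCl and 2,4,6-collidine at −78 °C acetylate only the primary hydroxyl, giving [5-hydroxy-2,6-dimethyl-11-oxo-3-(triethylsilyloxy)tricyclo[5.4.0.0^2,8]undec-9-en-6-yl]methyl acetate F10. Yamaguchi-type esterification with angelic acid 22 (2,4,6-trichlorobenzoyl chloride, Et3N, toluene, 80 °C) gives 6-(acetoxymethyl)-2,6-dimethyl-11-oxo-3-(triethylsilyloxy)tricyclo[5.4.0.0^2,8]undec-9-en-5-yl (Z)-2-methylbut-2-enoate F11, and HF·pyridine removes the silyl group to give 25.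

## Further compounds

F1 | step 6 | ethyl (5S,6E)-7-methyl-5-(pivaloyloxy)non-6-en-8-ynoate | C#C/C(C)=C/[C@@H](OC(=O)C(C)(C)C)CCCC(=O)OCC
F2 | step 6 | (5S,6E)-7-methyl-5-(pivaloyloxy)non-6-en-8-ynoic acid | C#C/C(C)=C/[C@@H](OC(=O)C(C)(C)C)CCCC(=O)O
F3 | step 6 | (5S,6E)-7-methyl-5-(pivaloyloxy)non-6-en-8-ynoyl chloride | C#C/C(C)=C/[C@@H](OC(=O)C(C)(C)C)CCCC(=O)Cl
F4 | step 6 | (3E,5S)-3-methyl-9-oxonona-3,8-dien-1-yn-5-yl pivalate (ketene) | C#C/C(C)=C/[C@@H](OC(=O)C(C)(C)C)CCC=C=O
F5 | step 10 | 5-(7-ethynyl-2-hydroxy-7-methylbicyclo[3.1.1]heptan-6-yl)-2-methoxy-2,5-dimethyl-1,3-dioxane (mixture at the orthoester carbon) | C#C[C@]1(C)[C@H]2CC[C@H](O)[C@@H]1[C@H]2C1(C)COC(C)(OC)OC1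
F6 | step 10 | 3-hydroxy-2-(7-ethynyl-2-hydroxy-7-methylbicyclo[3.1.1]heptan-6-yl)-2-methylpropyl acetate (C6 epimer of 17) | C#C[C@]1(C)[C@H]2CC[C@H](O)[C@@H]1[C@H]2[C@](C)(COC(C)=O)CO
F7 | step 16 | 6-(acetoxymethyl)-3-hydroxy-2,6-dimethyl-11-oxotricyclo[5.4.0.0^2,8]undec-9-en-5-yl benzoate | O=C(c1ccccc1)O[C@@H]1C[C@@H](O)[C@]2(C)[C@@H]3[C@@H]([C@H]2C(=O)C=C3)[C@@]1(C)COC(C)=O
F8 | step 16 | 6-(acetoxymethyl)-2,6-dimethyl-11-oxo-3-(triethylsilyloxy)tricyclo[5.4.0.0^2,8]undec-9-en-5-yl benzoate | O=C(c1ccccc1)O[C@@H]1C[C@@H](O[Si](CC)(CC)CC)[C@]2(C)[C@@H]3[C@@H]([C@H]2C(=O)C=C3)[C@@]1(C)COC(C)=O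
F9 | step 16 | 5-hydroxy-6-(hydroxymethyl)-2,6-dimethyl-3-(triethylsilyloxy)tricyclo[5.4.0.0^2,8]undec-9-en-11-one | O[C@@H]1C[C@@H](O[Si](CC)(CC)CC)[C@]2(C)[C@@H]3[C@@H]([C@H]2C(=O)C=C3)[C@@]1(C)CO
F10 | step 16 | [5-hydroxy-2,6-dimethyl-11-oxo-3-(triethylsilyloxy)tricyclo[5.4.0.0^2,8]undec-9-en-6-yl]methyl acetate | O[C@@H]1C[C@@H](O[Si](CC)(CC)CC)[C@]2(C)[C@@H]3[C@@H]([C@H]2C(=O)C=C3)[C@@]1(C)COC(C)=O
F11 | step 16 | 6-(acetoxymethyl)-2,6-dimethyl-11-oxo-3-(triethylsilyloxy)tricyclo[5.4.0.0^2,8]undec-9-en-5-yl (Z)-2-methylbut-2-enoate | C/C=C(/C)C(=O)O[C@@H]1C[C@@H](O[Si](CC)(CC)CC)[C@]2(C)[C@@H]3[C@@H]([C@H]2C(=O)C=C3)[C@@]1(C)COC(C)=O
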